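**Plan**

- Numbering: oxolane O1, C2 (3,4-dimethoxyphenyl), C3 (C9H2OH), C4 (OAc and C7'H2Ar', Ar' = 4-hydroxy-3-methoxyphenyl), C5. The retrosynthesis removes the acetyl, silyl and benzyl groups, returns C5 to a lactone carbonyl, cuts C4–O and C7'–Ar' in one operation, then C4=C7', then C2–C3.
- Enabling feature: C4 is a fully substituted ring carbon next to C5 that carries both an oxygen and the benzylic carbon C7'. With C5 as a lactone carbonyl and with Ar' and the C4 oxygen taken away, the ring O1–C2–C3–C4–C5 is an α-methylene-γ-butyrolactone whose C4=C7' bond accepts Ar' at C7' and oxygen at C4.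
- Forward: an auxiliary-controlled syn-aldol joins C2 to C3, lactonisation (O1–C5) closes the only ring, C9 is reduced to the alcohol level and silylated, and C7' is added by Mannich methylenation.
- After the key step the C5 carbonyl is taken down to CH2 through the lactol, the tertiary hydroxyl is acetylated and the two protecting groups are removed.
- Stereochemistry: C2 and C3 come from the (S)-4-benzyloxazolidinone syn-aldol, which becomes the trans lactone. C4 comes from substrate control, the oxidant entering anti to the C3 substituent. The O1–C2 bond is not broken afterwards.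

Key step: step 8

Remark on the chemistry: C9 is carried through the key step as a silyl ether at the alcohol oxidation level so that C3–H is not acidic; atom labels O1, C2–C5, C9 and C7' follow the target numbering throughout while systematic names use their own locants; commercial solutions of n-BuLi, LiN(i-Pr)2, Bu2BOTf and i-Bu2AlH are assumed.

**Route**

Step 1
Reactants: 1 (S)-4-benzyl-1,3-oxazolidin-2-one; 2 methyl 4-chloro-4-oxobutanoate
Product: 4 methyl 4-[(4S)-4-benzyl-2-oxo-1,3-oxazolidin-3-yl]-4-oxobutanoate, via N-lithio oxazolidinone 3 (not isolated)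
Conditions: n-BuLi, THF, −78 °C; then 2, −78 → 0 °C
Reagents that add atoms: none
Why: N-acylation of the lithiated oxazolidinone 3 by the acid chloride (imide formation by acyl substitution) is fast at low temperature and should leave the methyl ester untouched.

Step 2
Reactants: 4 methyl 4-[(4S)-4-benzyl-2-oxo-1,3-oxazolidin-3-yl]-4-oxobutanoate; 5 3,4-dimethoxybenzaldehyde (veratraldehyde)
Product: 7 methyl (3S,4S)-3-{[(4S)-4-benzyl-2-oxo-1,3-oxazolidin-3-yl]carbonyl}-4-(3,4-dimethoxyphenyl)-4-hydroxybutanoate (syn-aldol), via dibutylboron (Z)-enolate 6 (not isolated)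
Conditions: Bu2BOTf, i-Pr2NEt, CH2Cl2, 0 °C; then 5, −78 → 0 °C; pH 7 buffer, MeOH, H2O2, 0 °C
Reagents that add atoms: none
Why: Evans syn-aldol reaction, in which the (Z)-boron enolate 6 of the imide (the ester is not enolised) should add to 5 through a closed chair transition state on the face away from the benzyl group of the auxiliary, setting the future C3 and C2 as the (S,S) syn pair.

Step 3
Reactants: 7 syn-aldol adduct
Product: 9 (2S,3S)-2-(3,4-dimethoxyphenyl)-5-oxooxolane-3-carboxylic acid (trans), via hydroxy diacid 8 (not isolated)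
Conditions: LiOH, H2O2, THF/H2O, 0 °C → rt; aq. Na2SO3; 1 M HCl to pH 2, rt
Reagents that add atoms: hydrogen peroxide, OO; lithium hydroxide, [Li+].[OH-]
Why: Hydroperoxide attacks the exocyclic imide carbonyl (auxiliary removal by LiOOH hydrolysis) and hydroxide saponifies the methyl ester, and on acidification the γ-hydroxy diacid 8 should lactonise to the five-membered ring, in which the syn-aldol pair appears as trans C2/C3 with neither stereocentre touched.

Step 4
Reactants: 9 (2S,3S)-2-(3,4-dimethoxyphenyl)-5-oxooxolane-3-carboxylic acid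
Product: 10 (4R,5S)-5-(3,4-dimethoxyphenyl)-4-(hydroxymethyl)oxolan-2-one
Conditions: BH3·SMe2, THF, 0 °C → rt; MeOH
Reagents that add atoms: none
Why: Chemoselective borane reduction, in which the free carboxylic acid is reduced through its acyloxyborane far faster than the lactone, should bring C9 to the alcohol level with the ring intact.

Step 5
Reactants: 10 (4R,5S)-5-(3,4-dimethoxyphenyl)-4-(hydroxymethyl)oxolan-2-one
Product: 11 (4R,5S)-4-{[tert-butyl(diphenyl)silyl]oxymethyl}-5-(3,4-dimethoxyphenyl)oxolan-2-one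
Conditions: TBDPSCl, imidazole, CH2Cl2, 0 °C → rt
Reagents that add atoms: tert-butyl(chloro)diphenylsilane, CC(C)(C)[Si](Cl)(c1ccccc1)c1ccccc1
Why: Silylation of the primary alcohol under imidazole catalysis should give an ether that withstands the enolate, hydride and BF3·OEt2 steps that follow.

Step 6
Reactants: 11 (4R,5S)-4-{[tert-butyl(diphenyl)silyl]oxymethyl}-5-(3,4-dimethoxyphenyl)oxolan-2-one
Product: 15 (4R,5S)-4-{[tert-butyl(diphenyl)silyl]oxymethyl}-5-(3,4-dimethoxyphenyl)-3-methylideneoxolan-2-one, via lithium enolate 12 (not isolated), via Mannich base 13 (not isolated), via trimethylammonium iodide 14 (not isolated)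
Conditions: LiN(i-Pr)2, THF, −78 °C; Me2N=CH2+ I−, −78 °C → rt; MeI, MeOH, rt; aq. NaHCO3, CH2Cl2, rt
Reagents that add atoms: N,N-dimethylmethyleneiminium iodide, C=[N+](C)C.[I-]
Why: Mannich-type α-methylenation, in which enolate 12 is aminomethylated to 13, exhaustive methylation gives 14 and mild base should expel trimethylamine (E1cB) to place C7' as the exocyclic methylene, the C4 stereocentre of 13 being lost on purpose.

Step 7
Reactants: 16 1-(benzyloxy)-4-bromo-2-methoxybenzene
Product: 17 [4-(benzyloxy)-3-methoxyphenyl]magnesium bromide (THF solution, titrated)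
Conditions: Mg turnings, I2 (cat.), THF, 40 °C
Reagents that add atoms: magnesium, [Mg]
Why: Grignard reagent formation by insertion of magnesium into the aryl–bromine bond should proceed normally, since the benzyl and methyl ethers are inert to the reagent.

Step 8
Reactants: 15 (4R,5S)-4-{[tert-butyl(diphenyl)silyl]oxymethyl}-5-(3,4-dimethoxyphenyl)-3-methylideneoxolan-2-one; 17 [4-(benzyloxy)-3-methoxyphenyl]magnesium bromide
Product: 19 (3S,4R,5S)-3-[4-(benzyloxy)-3-methoxybenzyl]-4-{[tert-butyl(diphenyl)silyl]oxymethyl}-5-(3,4-dimethoxyphenyl)-3-hydroxyoxolan-2-one, via bromomagnesium enolate 18 (not isolated)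
Conditions: CuBr·SMe2 (10 mol %), THF, −78 °C, slow addition of 15 to 17; then 3-phenyl-2-(phenylsulfonyl)oxaziridine, −78 → −40 °C; aq. NH4Cl
Reagents that add atoms: 3-phenyl-2-(phenylsulfonyl)oxaziridine, O=S(=O)(c1ccccc1)N1OC1c1ccccc1
Why: Transmetalation of 17 to copper gives an arylcopper species that adds in 1,4-fashion to the exocyclic methylene of 15 (C7'–Ar' bond) and returns the metal to magnesium, leaving the bromomagnesium enolate 18, whose C4 then attacks the electrophilic oxygen of the N-sulfonyloxaziridine with loss of the sulfonimine (C4–O bond). The closest known reaction types are the copper-catalysed conjugate addition of aryl Grignard reagents to α-methylene-γ-butyrolactones and the oxaziridine α-hydroxylation of lactone enolates, joined here as a tandem conjugate addition–enolate oxidation. No ring is closed. The one new stereocentre, C4, is controlled by the neighbouring C3 substituent: the CH2OTBDPS group shields one face of the planar enolate, oxygen should enter anti to it, and C7' is thereby left cis to C9 as in the target. The step needs 1,4- over 1,2-addition, which copper catalysis at −78 °C secures, and it needs the enolate not to add to unreacted 15, which slow addition of 15 to the reagent and the fully substituted enolate carbon secure. Migration of the double bond into the ring is not expected, because C3 bears a silyloxymethyl group and no acyl group, so C3–H is not acidic.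

Step 9
Reactants: 19 α-hydroxy lactone
Product: 20 (3S,4R,5S)-3-[4-(benzyloxy)-3-methoxybenzyl]-4-{[tert-butyl(diphenyl)silyl]oxymethyl}-5-(3,4-dimethoxyphenyl)oxolane-2,3-diol (lactol, both anomers)
Conditions: i-Bu2AlH, CH2Cl2, −78 °C; aq. KNaC4H4O6
Reagents that add atoms: none
Why: Partial reduction of a γ-lactone with i-Bu2AlH at −78 °C should stop at the aluminium hemiacetal (lactone-to-lactol reduction), one extra equivalent covering the free tertiary hydroxyl while the silyl and benzyl ethers are inert.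

Step 10
Reactants: 20 lactol
Product: 22 (3S,4R,5S)-3-[4-(benzyloxy)-3-methoxybenzyl]-4-{[tert-butyl(diphenyl)silyl]oxymethyl}-5-(3,4-dimethoxyphenyl)oxolan-3-ol, via oxocarbenium ion 21 (not isolated)
Conditions: Et3SiH, BF3·OEt2, CH2Cl2, −78 → −40 °C; aq. NaHCO3
Reagents that add atoms: none
Why: Ionic hydrogenation, in which BF3·OEt2 ionises the lactol to the oxocarbenium ion 21 and Et3SiH delivers hydride to C5 (not a stereocentre), should leave the O1–C2 bond and therefore the C2 configuration intact at low temperature.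

Step 11
Reactants: 22 tertiary alcohol
Product: 23 (3S,4R,5S)-3-[4-(benzyloxy)-3-methoxybenzyl]-4-{[tert-butyl(diphenyl)silyl]oxymethyl}-5-(3,4-dimethoxyphenyl)oxolan-3-yl acetate
Conditions: Ac2O, DMAP, Et3N, CH2Cl2, rt → 40 °C
Reagents that add atoms: acetic anhydride, CC(=O)OC(C)=O
Why: DMAP-catalysed acyl transfer is the standard acetylation of hindered tertiary alcohols and should meet no competition, since no other free hydroxyl is present.

Step 12
Reactants: 23 silyl ether acetate
Product: 24 (3S,4R,5S)-3-[4-(benzyloxy)-3-methoxybenzyl]-5-(3,4-dimethoxyphenyl)-4-(hydroxymethyl)oxolan-3-yl acetate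
Conditions: HF·pyridine, pyridine, THF, 0 °C → rt
Reagents that add atoms: none
Why: Fluoride-driven silyl ether cleavage under buffered, weakly acidic conditions should free the C9 hydroxyl without the acetyl migration or ester cleavage that basic fluoride could cause.

Step 13
Reactants: 24 benzyl ether
Product: 25 (3S,4R,5S)-5-(3,4-dimethoxyphenyl)-3-(4-hydroxy-3-methoxybenzyl)-4-(hydroxymethyl)oxolan-3-yl acetate (target; 2S,3R,4S in the target numbering)
Conditions: H2 (1 atm), Pd/C, EtOAc, rt, stopped on consumption of 24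
Reagents that add atoms: none
Why: Catalytic hydrogenolysis of the aryl benzyl ether is fast under neutral conditions and should be complete before the cyclic benzylic O1–C2 bond, the acetate or the arenes are affected.

**Compound list**

1 | (S)-4-benzyl-1,3-oxazolidin-2-one | O=C1N[C@@H](Cc2ccccc2)CO1 | starting material
2 | methyl 4-chloro-4-oxobutanoate | COC(=O)CCC(Cl)=O | starting material
3 | N-lithio derivative of 1 | [Li]N1[C@@H](Cc2ccccc2)COC1=O | intermediate
4 | methyl 4-[(4S)-4-benzyl-2-oxo-1,3-oxazolidin-3-yl]-4-oxobutanoate | COC(=O)CCC(=O)N1[C@@H](Cc2ccccc2)COC1=O | intermediate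
5 | 3,4-dimethoxybenzaldehyde | COc1ccc(C=O)cc1OC | starting material
6 | dibutylboron (Z)-enolate of 4 | COC(=O)C/C=C(\OB(CCCC)CCCC)N1[C@@H](Cc2ccccc2)COC1=O | intermediate
7 | methyl (3S,4S)-3-{[(4S)-4-benzyl-2-oxo-1,3-oxazolidin-3-yl]carbonyl}-4-(3,4-dimethoxyphenyl)-4-hydroxybutanoate | COC(=O)C[C@H](C(=O)N1[C@@H](Cc2ccccc2)COC1=O)[C@H](O)c1ccc(OC)c(OC)c1 | intermediate
8 | (2S)-2-[(S)-(3,4-dimethoxyphenyl)(hydroxy)methyl]butanedioic acid (dilithium salt in the flask) | OC(=O)C[C@H](C(=O)O)[C@H](O)c1ccc(OC)c(OC)c1 | intermediate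
9 | (2S,3S)-2-(3,4-dimethoxyphenyl)-5-oxooxolane-3-carboxylic acid | O=C1C[C@H](C(=O)O)[C@@H](c2ccc(OC)c(OC)c2)O1 | intermediate
10 | (4R,5S)-5-(3,4-dimethoxyphenyl)-4-(hydroxymethyl)oxolan-2-one | O=C1C[C@H](CO)[C@@H](c2ccc(OC)c(OC)c2)O1 | intermediate
11 | (4R,5S)-4-{[tert-butyl(diphenyl)silyl]oxymethyl}-5-(3,4-dimethoxyphenyl)oxolan-2-one | O=C1C[C@H](CO[Si](c2ccccc2)(c2ccccc2)C(C)(C)C)[C@@H](c2ccc(OC)c(OC)c2)O1 | intermediate
12 | lithium enolate of 11 | [Li]OC1=C[C@H](CO[Si](c2ccccc2)(c2ccccc2)C(C)(C)C)[C@@H](c2ccc(OC)c(OC)c2)O1 | intermediate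
13 | (3R,4R,5S)-4-{[tert-butyl(diphenyl)silyl]oxymethyl}-5-(3,4-dimethoxyphenyl)-3-[(dimethylamino)methyl]oxolan-2-one (3,4-trans) | O=C1[C@@H](CN(C)C)[C@H](CO[Si](c2ccccc2)(c2ccccc2)C(C)(C)C)[C@@H](c2ccc(OC)c(OC)c2)O1 | intermediate
14 | N-methyl iodide (trimethylammonium iodide) of 13 | O=C1[C@@H](C[N+](C)(C)C)[C@H](CO[Si](c2ccccc2)(c2ccccc2)C(C)(C)C)[C@@H](c2ccc(OC)c(OC)c2)O1.[I-] | intermediate
15 | (4R,5S)-4-{[tert-butyl(diphenyl)silyl]oxymethyl}-5-(3,4-dimethoxyphenyl)-3-methylideneoxolan-2-one | O=C1C(=C)[C@H](CO[Si](c2ccccc2)(c2ccccc2)C(C)(C)C)[C@@H](c2ccc(OC)c(OC)c2)O1 | intermediate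
16 | 1-(benzyloxy)-4-bromo-2-methoxybenzene | COc1cc(Br)ccc1OCc1ccccc1 | starting material
17 | [4-(benzyloxy)-3-methoxyphenyl]magnesium bromide | COc1cc([Mg]Br)ccc1OCc1ccccc1 | intermediate
18 | bromomagnesium enolate of the 3-[4-(benzyloxy)-3-methoxybenzyl] lactone | Br[Mg]OC1=C(Cc2ccc(OCc3ccccc3)c(OC)c2)[C@H](CO[Si](c2ccccc2)(c2ccccc2)C(C)(C)C)[C@@H](c2ccc(OC)c(OC)c2)O1 | intermediate
19 | (3S,4R,5S)-3-[4-(benzyloxy)-3-methoxybenzyl]-4-{[tert-butyl(diphenyl)silyl]oxymethyl}-5-(3,4-dimethoxyphenyl)-3-hydroxyoxolan-2-one | O=C1[C@](O)(Cc2ccc(OCc3ccccc3)c(OC)c2)[C@H](CO[Si](c2ccccc2)(c2ccccc2)C(C)(C)C)[C@@H](c2ccc(OC)c(OC)c2)O1 | intermediate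
20 | (3S,4R,5S)-3-[4-(benzyloxy)-3-methoxybenzyl]-4-{[tert-butyl(diphenyl)silyl]oxymethyl}-5-(3,4-dimethoxyphenyl)oxolane-2,3-diol (anomeric mixture) | OC1[C@](O)(Cc2ccc(OCc3ccccc3)c(OC)c2)[C@H](CO[Si](c2ccccc2)(c2ccccc2)C(C)(C)C)[C@@H](c2ccc(OC)c(OC)c2)O1 | intermediate
21 | cyclic oxocarbenium ion from 20 | C1[C@](O)(Cc2ccc(OCc3ccccc3)c(OC)c2)[C@H](CO[Si](c2ccccc2)(c2ccccc2)C(C)(C)C)[C@@H](c2ccc(OC)c(OC)c2)[O+]=1 | intermediate
22 | (3S,4R,5S)-3-[4-(benzyloxy)-3-methoxybenzyl]-4-{[tert-butyl(diphenyl)silyl]oxymethyl}-5-(3,4-dimethoxyphenyl)oxolan-3-ol | C1[C@](O)(Cc2ccc(OCc3ccccc3)c(OC)c2)[C@H](CO[Si](c2ccccc2)(c2ccccc2)C(C)(C)C)[C@@H](c2ccc(OC)c(OC)c2)O1 | intermediate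
23 | (3S,4R,5S)-3-[4-(benzyloxy)-3-methoxybenzyl]-4-{[tert-butyl(diphenyl)silyl]oxymethyl}-5-(3,4-dimethoxyphenyl)oxolan-3-yl acetate | C1[C@](OC(C)=O)(Cc2ccc(OCc3ccccc3)c(OC)c2)[C@H](CO[Si](c2ccccc2)(c2ccccc2)C(C)(C)C)[C@@H](c2ccc(OC)c(OC)c2)O1 | intermediate
24 | (3S,4R,5S)-3-[4-(benzyloxy)-3-methoxybenzyl]-5-(3,4-dimethoxyphenyl)-4-(hydroxymethyl)oxolan-3-yl acetate | C1[C@](OC(C)=O)(Cc2ccc(OCc3ccccc3)c(OC)c2)[C@H](CO)[C@@H](c2ccc(OC)c(OC)c2)O1 | intermediate
25 | (3S,4R,5S)-5-(3,4-dimethoxyphenyl)-3-(4-hydroxy-3-methoxybenzyl)-4-(hydroxymethyl)oxolan-3-yl acetate | COc1cc(C[C@@]2(OC(C)=O)CO[C@H](c3ccc(OC)c(OC)c3)[C@H]2CO)ccc1O | target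

**Step count and risks**

Total step count: 13. Longest linear sequence: 12 steps (steps 1 to 6 and 8 to 13, from 1); step 7 is a one-step branch.

Step 8 is the most likely to fail. The bromomagnesium enolate may add to unreacted 15 (Michael oligomerisation). It may also take up oxygen too slowly and be captured by the sulfonimine, or be oxidised with poor facial selectivity. The fallback forms the same two bonds in the reverse order with known reactions. From 15, nucleophilic epoxidation of the Weitz–Scheffer type (t-BuOOH, DBU, CH2Cl2, 0 °C → rt) should give the spiro-epoxy lactone (3R,6S,7R)-7-{[tert-butyl(diphenyl)silyl]oxymethyl}-6-(3,4-dimethoxyphenyl)-1,5-dioxaspiro[2.4]heptan-4-one F1, with the epoxide oxygen anti to the C3 substituent. Copper-catalysed opening of the epoxide at its unhindered methylene carbon by 17 (CuI 10 mol %, THF, −40 °C; aq. NH4Cl) then forms C7'–Ar' without touching C4 and comes back to the route at 19.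

Step 10 is the second risk. BF3·OEt2 may ionise the benzylic O1–C2 bond next to the electron-rich arene as well as the lactol, which would lead to epimerisation at C2, Friedel–Crafts closure onto Ar' or reductive ring opening. The fallback closes the ring from the other end without a hydride donor. From 20, NaBH4 (MeOH, 0 °C) should reduce the open hydroxy-aldehyde form to the triol (1S,2R,3S)-3-[4-(benzyloxy)-3-methoxybenzyl]-2-{[tert-butyl(diphenyl)silyl]oxymethyl}-1-(3,4-dimethoxyphenyl)butane-1,3,4-triol F2. Catalytic 10-camphorsulfonic acid (CH2Cl2, 0 °C, short contact) should then close the oxolane by 5-exo attack of the C5 hydroxyl on the C2 benzylic cation. The 2,3-trans ring is expected as the more stable product, and the route is rejoined at 22.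

Step 11 is the third risk. Acyl transfer to the tertiary hydroxyl, which is flanked by C3 and C7', may be too slow, and forcing it may cause loss of the silyl ether or acid-promoted opening at C2. The fallback acylates a preformed alkoxide in place of the neutral alcohol. From 22, deprotonation with KN(SiMe3)2 (THF, −78 °C) should give the potassium alkoxide of 22 F3, which is O-acylated by acetyl chloride (−78 → 0 °C) and comes back to the route at 23.

**Further compounds**

F1 | step 8 | (3R,6S,7R)-7-{[tert-butyl(diphenyl)silyl]oxymethyl}-6-(3,4-dimethoxyphenyl)-1,5-dioxaspiro[2.4]heptan-4-one | O=C1[C@]2(CO2)[C@H](CO[Si](c3ccccc3)(c3ccccc3)C(C)(C)C)[C@@H](c3ccc(OC)c(OC)c3)O1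
F2 | step 10 | (1S,2R,3S)-3-[4-(benzyloxy)-3-methoxybenzyl]-2-{[tert-butyl(diphenyl)silyl]oxymethyl}-1-(3,4-dimethoxyphenyl)butane-1,3,4-triol | OC[C@](O)(Cc1ccc(OCc2ccccc2)c(OC)c1)[C@H](CO[Si](c1ccccc1)(c1ccccc1)C(C)(C)C)[C@@H](c1ccc(OC)c(OC)c1)O
F3 | step 11 | potassium alkoxide of 22 | C1[C@](O[K])(Cc2ccc(OCc3ccccc3)c(OC)c2)[C@H](CO[Si](c2ccccc2)(c2ccccc2)C(C)(C)C)[C@@H](c2ccc(OC)c(OC)c2)O1
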